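A straight line of product against time tempts one to read a low order in whatever falls during the run. The winter flask is the flask asked about, and the summer flask differs from it in its charge of starting material.

| flask | starting material | reagent | free catalyst | added ligand | remark |
|---|---|---|---|---|---|
| winter | 0.30 M | 0.30 M | 6 mM | 6.8 mM | the very flask that is asked about, followed so far |
| summer | 0.20 M | 0.30 M | 6 mM | 6.8 mM | run made earlier |
| flask | 0.30 M | 0.300 M | 6.0 mM | 6.8 mM |  |

| run | time / h | product / % | starting material / % |
|---|---|---|---|
| winter | 0.333 | 0.6 | 97.5 |
| winter | 0.833 | 3.6 | 96.3 |
| winter | 1.50 | 6.0 | 93.8 |
| winter | 2.50 | 10.6 | 89.2 |
| summer | 0.500 | 3.6 | 96.4 |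
| summer | 1.33 | 7.7 | 91.3 |
| summer | 2.50 | 14.9 | 84.6 |
| summer | 4.00 | 23.7 | 74.3 |

(scatter of a reading: 0.5 percentage points)

* apparent order in reagent when 10% of the starting material are converted (percent change of the rate of making product for one percent more reagent charged)
* apparent order in free catalyst when 10% of the starting material are converted (percent change of the rate of making product for one percent more free catalyst charged)

- no earlier run changes the charge of free catalyst; that part of a forecast is a guess
- no earlier run changes the charge of reagent; that part of a forecast is a guess

What does the winter flask make per hour? Take the mean rate, meaning the product made by the last reading divided by the time of that reading: 0.0127 M/h. One reading's scatter makes this uncertain by 4.72%.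

And the summer flask? Its mean rate is 0.0118 M/h, a little less than the winter mean, though it was charged with 0.20 M of starting material against 0.30 M. So across these two runs a third less starting material charged goes with a mean rate only 6.84% lower, a reading that lies within the scatter of the last points.

Is the curve fairly replaced by its mean? In the summer flask the rate is 0.0116 M/h up to 1.33 h and 0.0120 M/h afterwards, so yes, within scatter.

Then is the order in reagent small? That does not follow. If reagent is used one for one, it falls 15.8% across the summer flask. An order of 0.5 then means about 7.90% off the rate from start to end, while the early stretch is read to 6.49%. No run changes the charge of reagent or of free catalyst, so my own commitment is a guess: about 0.5 in reagent, with a wide margin, and about 1 in free catalyst.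

The forecast gives 0.15 in reagent and 1 in free catalyst, holding that “the order in reagent looks small”.

The flask gives 0.54 in reagent and 1.3 in free catalyst.

    reagent + free catalyst ⇌ catalyst intermediate A (K = 8.10 /M, k = 390 /M/h)
    catalyst intermediate A → by-product + catalyst intermediate B (k = 15.0 /h)
    starting material + catalyst intermediate B ⇌ catalyst intermediate C (K = 130 /M, k = 250 /M/h)
    catalyst intermediate C → free catalyst + product (k = 10.0 /h)
    free catalyst + added ligand ⇌ idle complex, settled at all times (K = 1700 /M)

Carried forward, the mean rate puts the flask's product at 25.4% after 6.00 h, and the flask stands at 24.6%. Part of the order in reagent comes from the association of free catalyst with added ligand: in the same flask run without that association, the order in reagent is 0.20 instead of 0.54. This idle complex lies outside the working round (off-cycle), and after 3.00 h it holds 53.0% of the catalyst charged.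

The data are simulated on assumed constants, and the scatter is random.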